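**Retrosynthetic overview**

- Target ⇒ 7-hydroxycoumarin + primary C-11 alcohol (Mitsunobu C–O bond).
- C-9–C-11 bond and the C-7 alkene ⇒ trans-fused enedione: conjugate addition of a hydroxymethyl equivalent anti to the angular methyl, then enolate → enol triflate → C–H.
- Ring A (closed last) ⇒ C-2–C-3 bond by ester methylenation/ring-closing metathesis onto an allyl group; C-4–C-5 bond by Mukaiyama–Michael addition anti to that allyl group.
- Ring B is the former arene: oxidative para-allylation of 2,4-dimethylphenol creates the C-10 quaternary centre and both enones in one step.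
- Absolute configuration comes from a catalyst-controlled Michael step on the racemic dienone; ring order B (from the arene) → A.

Assumption: locants C-1 to C-11 in the text are drimane locants of the target (C-3 ketone, C-4 gem-dimethyl carbon, C-5/C-10 ring fusion, C-9 bearing C-11H2O). Dienone 3 is made as a racemate and only its (R)-enantiomer leads on, so step 2 cannot exceed 50 %. The catalyst antipode in step 2 is assigned by analogy with cyclohexenone; if the facial sense is reversed, the enantiomeric catalyst is used.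

**Route**

Step 1
Reactants: 1 2,4-dimethylphenol; 2 allyltrimethylsilane
Product: 3 rac-2,4-dimethyl-4-(prop-2-en-1-yl)cyclohexa-2,5-dien-1-one
Conditions: PhI(OAc)2, HFIP/CH2Cl2, −15 to 0 °C
Reagents that add atoms: allyltrimethylsilane, C=CC[Si](C)(C)C
Why: Oxidative dearomatisation (aromatic ring umpolung) in which PhI(OAc)2 turns the phenol into a phenoxonium species that the allylsilane traps at the methyl-bearing para carbon (Hosomi–Sakurai-type SE2′ attack), giving a quaternary C-10 that cannot re-aromatise and is formed as a racemate.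

Step 2
Reactants: 3 rac-2,4-dimethyl-4-(prop-2-en-1-yl)cyclohexa-2,5-dien-1-one; 4 1-methoxy-2-methyl-1-(trimethylsilyloxy)prop-1-ene
Product: 5 methyl 2-[(1S,6S)-4,6-dimethyl-6-(prop-2-en-1-yl)-3-(trimethylsilyloxy)cyclohexa-2,4-dien-1-yl]-2-methylpropanoate
Conditions: (R)-o-tolyl-CBS oxazaborolidine·HNTf2 (20 mol %), Ph3P=O (25 mol %), toluene, −40 to −20 °C; non-aqueous work-up, used crude
Reagents that add atoms: 1-methoxy-2-methyl-1-(trimethylsilyloxy)prop-1-ene, COC(O[Si](C)(C)C)=C(C)C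
Why: Proposed new method: the chiral oxazaborolidinium ion binds the single carbonyl syn to its only α-C–H, so addition occurs at the β-carbon of the unsubstituted enone arm (the α-methyl arm is less electrophilic and more hindered) and one face of C-5 is left open in both enantiomers of 3, so the ketene acetal gives from (R)-3 the adduct with the new C-4–C-5 bond anti to allyl (5, C-5 set by the catalyst) and from (S)-3 its syn diastereomer, which is removed after step 3 — a catalyst-controlled divergent resolution whose closest known type is the enantioselective Mukaiyama–Michael addition of this same ketene acetal to cyclohexenone under chiral oxazaborolidinium catalysis.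

Step 3
Reactants: 5 methyl 2-[(1S,6S)-4,6-dimethyl-6-(prop-2-en-1-yl)-3-(trimethylsilyloxy)cyclohexa-2,4-dien-1-yl]-2-methylpropanoate; 6 Tebbe reagent Cp2Ti(μ-CH2)(μ-Cl)AlMe2; 7 water
Product: 10 (4aS,8aS)-1,1,4a,6-tetramethyl-3,4,4a,8a-tetrahydronaphthalene-2,7(1H,8H)-dione, via methyl enol ether 8 (not isolated), via bicyclic bis-enol ether 9 (not isolated)
Conditions: 6 (4 equiv), pyridine (cat.), THF, 0 to 25 °C, then 65 °C; then 1 M HCl, THF, 0 °C; chromatography removes the cis-fused isomer, one recrystallisation raises the ee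
Reagents that add atoms: water, O
Why: Tandem Tebbe methylenation of the ester and titanium-alkylidene ring-closing olefin metathesis (olefinic-ester cyclisation) closes ring A between the allyl CH and the former ester carbon, acid hydrolysis of both enol ethers frees the two ketones, and no stereocentre is touched, so the trans ring fusion follows from the anti arrangement set in step 2.

Step 4
Reactants: 10 (4aS,8aS)-1,1,4a,6-tetramethyl-3,4,4a,8a-tetrahydronaphthalene-2,7(1H,8H)-dione; 11 {[dimethyl(propan-2-yloxy)silyl]methyl}magnesium chloride; 12 Comins' reagent, N-(5-chloropyridin-2-yl)-1,1,1-trifluoro-N-(trifluoromethylsulfonyl)methanesulfonamide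
Product: 14 (4R,4aR,8aS)-4-{[dimethyl(propan-2-yloxy)silyl]methyl}-3,4a,8,8-tetramethyl-7-oxo-1,4,4a,5,6,7,8,8a-octahydronaphthalen-2-yl trifluoromethanesulfonate, via chloromagnesium enolate 13 (not isolated)
Conditions: 11 (2.4 equiv), CuBr·SMe2 (1.2 equiv), THF, −78 to −30 °C; then 12, −78 °C to rt
Reagents that add atoms: {[dimethyl(propan-2-yloxy)silyl]methyl}magnesium chloride, CC(C)O[Si](C)(C)C[Mg]Cl; Comins' reagent, O=S(=O)(N(c1ccc(Cl)cn1)S(=O)(=O)C(F)(F)F)C(F)(F)F
Why: Organocuprate conjugate addition of the Tamao hydroxymethyl-anion equivalent to the enone proceeds by axial attack anti to the axial C-10 methyl, which sets C-9 with its CH2 group trans to that methyl, and the regiodefined enolate is trapped as the enol triflate, the saturated C-3 ketone being inert to the cuprate.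

Step 5
Reactants: 14 (4R,4aR,8aS)-4-{[dimethyl(propan-2-yloxy)silyl]methyl}-3,4a,8,8-tetramethyl-7-oxo-1,4,4a,5,6,7,8,8a-octahydronaphthalen-2-yl trifluoromethanesulfonate
Product: 15 (4aR,5S,8aS)-5-{[dimethyl(propan-2-yloxy)silyl]methyl}-1,1,4a,6-tetramethyl-3,4,4a,5,8,8a-hexahydronaphthalen-2(1H)-one
Conditions: Pd(OAc)2 (5 mol %), PPh3 (10 mol %), HCO2H, Bu3N, DMF, 60 °C
Reagents that add atoms: none
Why: Palladium-catalysed formate reduction of the enol triflate (Cacchi reduction) replaces OTf by H and leaves the C-7=C-8 double bond exactly where the enolate was, with no stereocentre involved.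

Step 6
Reactants: 15 (4aR,5S,8aS)-5-{[dimethyl(propan-2-yloxy)silyl]methyl}-1,1,4a,6-tetramethyl-3,4,4a,5,8,8a-hexahydronaphthalen-2(1H)-one; 16 hydrogen peroxide
Product: 17 (4aR,5S,8aS)-5-(hydroxymethyl)-1,1,4a,6-tetramethyl-3,4,4a,5,8,8a-hexahydronaphthalen-2(1H)-one
Conditions: 30 % H2O2, KHCO3, THF/MeOH, 50 °C
Reagents that add atoms: hydrogen peroxide, OO
Why: Tamao–Fleming oxidation converts the primary C–Si bond of the alkoxysilane into C–OH at the non-stereogenic CH2, so C-5, C-9 and C-10 are untouched.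

Step 7
Reactants: 17 (4aR,5S,8aS)-5-(hydroxymethyl)-1,1,4a,6-tetramethyl-3,4,4a,5,8,8a-hexahydronaphthalen-2(1H)-one; 18 7-hydroxy-2H-chromen-2-one (umbelliferone)
Product: 19 7-{[(1S,4aS,8aR)-2,5,5,8a-tetramethyl-6-oxo-1,4,4a,5,6,7,8,8a-octahydronaphthalen-1-yl]methoxy}-2H-chromen-2-one
Conditions: PPh3, DIAD, THF, 0 °C to rt
Reagents that add atoms: 7-hydroxy-2H-chromen-2-one, Oc1ccc2ccc(=O)oc2c1
Why: Mitsunobu etherification of the primary alcohol with the acidic phenol (pKa about 8) forms the aryl ether at CH2, so all three stereocentres are retained and the product is the target.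

**Compound list**

1 | 2,4-dimethylphenol | Cc1ccc(O)c(C)c1 | starting material
2 | allyltrimethylsilane | C=CC[Si](C)(C)C | starting material
3 | rac-2,4-dimethyl-4-(prop-2-en-1-yl)cyclohexa-2,5-dien-1-one (racemate; the (R)-enantiomer leads on) | C=CCC1(C)C=CC(=O)C(C)=C1 | intermediate
4 | 1-methoxy-2-methyl-1-(trimethylsilyloxy)prop-1-ene | COC(O[Si](C)(C)C)=C(C)C | starting material
5 | methyl 2-[(1S,6S)-4,6-dimethyl-6-(prop-2-en-1-yl)-3-(trimethylsilyloxy)cyclohexa-2,4-dien-1-yl]-2-methylpropanoate | C=CC[C@@]1(C)C=C(C)C(O[Si](C)(C)C)=C[C@@H]1C(C)(C)C(=O)OC | intermediate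
6 | Tebbe reagent Cp2Ti(μ-CH2)(μ-Cl)AlMe2 (bridging chloride drawn with formal charges on Al and Cl) | C[Al-]1(C)C[Ti](C2C=CC=C2)(C2C=CC=C2)[Cl+]1 | starting material
7 | water | O | starting material
8 | trimethyl{[(3S,4S)-3-(3-methoxy-2-methylbut-3-en-2-yl)-4,6-dimethyl-4-(prop-2-en-1-yl)cyclohexa-1,5-dien-1-yl]oxy}silane | C=CC[C@@]1(C)C=C(C)C(O[Si](C)(C)C)=C[C@@H]1C(C)(C)C(=C)OC | intermediate
9 | {[(4aS,8aS)-7-methoxy-3,4a,8,8-tetramethyl-4a,5,8,8a-tetrahydronaphthalen-2-yl]oxy}trimethylsilane | COC1=CC[C@@]2(C)C=C(C)C(O[Si](C)(C)C)=C[C@@H]2C1(C)C | intermediate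
10 | (4aS,8aS)-1,1,4a,6-tetramethyl-3,4,4a,8a-tetrahydronaphthalene-2,7(1H,8H)-dione (trans-fused) | CC1=C[C@]2(C)CCC(=O)C(C)(C)[C@H]2CC1=O | intermediate
11 | {[dimethyl(propan-2-yloxy)silyl]methyl}magnesium chloride | CC(C)O[Si](C)(C)C[Mg]Cl | starting material
12 | Comins' reagent, N-(5-chloropyridin-2-yl)-1,1,1-trifluoro-N-(trifluoromethylsulfonyl)methanesulfonamide | O=S(=O)(N(c1ccc(Cl)cn1)S(=O)(=O)C(F)(F)F)C(F)(F)F | starting material
13 | chloromagnesium (4R,4aR,8aS)-4-{[dimethyl(propan-2-yloxy)silyl]methyl}-3,4a,8,8-tetramethyl-7-oxo-1,4,4a,5,6,7,8,8a-octahydronaphthalen-2-olate | CC1=C(O[Mg]Cl)C[C@@H]2C(C)(C)C(=O)CC[C@@]2(C)[C@H]1C[Si](C)(C)OC(C)C | intermediate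
14 | (4R,4aR,8aS)-4-{[dimethyl(propan-2-yloxy)silyl]methyl}-3,4a,8,8-tetramethyl-7-oxo-1,4,4a,5,6,7,8,8a-octahydronaphthalen-2-yl trifluoromethanesulfonate | CC1=C(OS(=O)(=O)C(F)(F)F)C[C@@H]2C(C)(C)C(=O)CC[C@@]2(C)[C@H]1C[Si](C)(C)OC(C)C | intermediate
15 | (4aR,5S,8aS)-5-{[dimethyl(propan-2-yloxy)silyl]methyl}-1,1,4a,6-tetramethyl-3,4,4a,5,8,8a-hexahydronaphthalen-2(1H)-one | CC1=CC[C@@H]2C(C)(C)C(=O)CC[C@@]2(C)[C@H]1C[Si](C)(C)OC(C)C | intermediate
16 | hydrogen peroxide | OO | starting material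
17 | (4aR,5S,8aS)-5-(hydroxymethyl)-1,1,4a,6-tetramethyl-3,4,4a,5,8,8a-hexahydronaphthalen-2(1H)-one | CC1=CC[C@@H]2C(C)(C)C(=O)CC[C@@]2(C)[C@H]1CO | intermediate
18 | 7-hydroxy-2H-chromen-2-one (umbelliferone) | Oc1ccc2ccc(=O)oc2c1 | starting material
19 | 7-{[(1S,4aS,8aR)-2,5,5,8a-tetramethyl-6-oxo-1,4,4a,5,6,7,8,8a-octahydronaphthalen-1-yl]methoxy}-2H-chromen-2-one | CC1=CC[C@@H]2C(C)(C)C(=O)CC[C@@]2(C)[C@H]1COc1ccc2ccc(=O)oc2c1 | target

**Totals**

Total step count: 7. Longest linear sequence: 7 steps (1 → 19).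

**Steps most likely to fail, with fallbacks**

Step 2 is the weakest step. The strong Lewis acid may trigger allyl migration and re-aromatisation of 3, and C-5 lies between two fully substituted carbons. Because it is a resolution, any substrate preference for attack anti to allyl lowers the ee of 5.

The fallback replaces the resolution by a desymmetrisation of a prochiral dienone. It sets out from 2, with commercial 4-methylphenol in place of 1. The step 1 protocol gives 4-methyl-4-(prop-2-en-1-yl)cyclohexa-2,5-dien-1-one F1, whose two enones are enantiotopic. The o-tolyl-CBS oxazaborolidine·HNTf2 catalyst (using the enantiomer that leads to the 1S,6S adduct) and 4 then add once to give methyl 2-methyl-2-[(1S,6S)-6-methyl-6-(prop-2-en-1-yl)-3-(trimethylsilyloxy)cyclohexa-2,4-dien-1-yl]propanoate F2, with the ee fixed by the catalyst alone. The step 3 protocol with 6 and 7 passes through trimethyl{[(3S,4S)-3-(3-methoxy-2-methylbut-3-en-2-yl)-4-methyl-4-(prop-2-en-1-yl)cyclohexa-1,5-dien-1-yl]oxy}silane F3 and {[(4aS,8aS)-7-methoxy-4a,8,8-trimethyl-4a,5,8,8a-tetrahydronaphthalen-2-yl]oxy}trimethylsilane F4 to (4aS,8aS)-1,1,4a-trimethyl-3,4,4a,8a-tetrahydronaphthalene-2,7(1H,8H)-dione F5. α-Iodination (I2, pyridine, CH2Cl2) gives (4aR,8aS)-6-iodo-1,1,4a-trimethyl-3,4,4a,8a-tetrahydronaphthalene-2,7(1H,8H)-dione F6. Stille methylation (Me4Sn, Pd2(dba)3, AsPh3, CuI, NMP) then installs the C-8 methyl and comes back to the route at 10, two steps longer.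

Step 3 is the second risk. The ester is neopentyl-like, and the titanium alkylidene must close onto a hindered 1,1-disubstituted enol ether.

The fallback avoids carbonyl olefination: the enol ether is made by enolisation and the ring is closed with ruthenium. It sets out from 3. 3-Methylbutan-2-one is first converted (Me3SiCl, NaI, Et3N, MeCN) into trimethyl[(3-methylbut-2-en-2-yl)oxy]silane F7. This replaces 4 under the step 2 catalyst and gives 3-[(1S,6S)-4,6-dimethyl-6-(prop-2-en-1-yl)-3-(trimethylsilyloxy)cyclohexa-2,4-dien-1-yl]-3-methylbutan-2-one F8. Kinetic silylation of the methyl ketone (LiN(iPr)2, Me3SiCl, THF, −78 °C) gives trimethyl{[(3S,4S)-4,6-dimethyl-3-[2-methyl-3-(trimethylsilyloxy)but-3-en-2-yl]-4-(prop-2-en-1-yl)cyclohexa-1,5-dien-1-yl]oxy}silane F9. Ring-closing metathesis with the second-generation Grubbs catalyst (H2IMes)(PCy3)Cl2Ru=CHPh in toluene at 80 °C gives [(4aS,8aS)-3,4a,8,8-tetramethyl-4a,5,8,8a-tetrahydronaphthalene-2,7-diyl]bis(oxy)bis(trimethylsilane) F10. Dilute HCl then returns to the route at 10.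

Step 1 is the third risk. The free ortho position C-6 can be attacked directly, or reached by [3,3] shift of the allyl group, and either path re-aromatises.

The fallback blocks that position before dearomatisation. It sets out from 1. Bromination (N-bromosuccinimide, MeCN, 0 °C) gives 2-bromo-4,6-dimethylphenol F11. The step 1 protocol with 2 then gives rac-2-bromo-4,6-dimethyl-4-(prop-2-en-1-yl)cyclohexa-2,5-dien-1-one F12, in which neither ortho carbon carries hydrogen. Hydrodebromination of the α-bromo enone (Pd(PPh3)4, HCO2H, Et3N, DMF, 60 °C) comes back to the route at 3.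

**Further compounds**

F1 | step 2 | 4-methyl-4-(prop-2-en-1-yl)cyclohexa-2,5-dien-1-one | C=CCC1(C)C=CC(=O)C=C1
F2 | step 2 | methyl 2-methyl-2-[(1S,6S)-6-methyl-6-(prop-2-en-1-yl)-3-(trimethylsilyloxy)cyclohexa-2,4-dien-1-yl]propanoate | C=CC[C@@]1(C)C=CC(O[Si](C)(C)C)=C[C@@H]1C(C)(C)C(=O)OC
F3 | step 2 | trimethyl{[(3S,4S)-3-(3-methoxy-2-methylbut-3-en-2-yl)-4-methyl-4-(prop-2-en-1-yl)cyclohexa-1,5-dien-1-yl]oxy}silane | C=CC[C@@]1(C)C=CC(O[Si](C)(C)C)=C[C@@H]1C(C)(C)C(=C)OC
F4 | step 2 | {[(4aS,8aS)-7-methoxy-4a,8,8-trimethyl-4a,5,8,8a-tetrahydronaphthalen-2-yl]oxy}trimethylsilane | COC1=CC[C@@]2(C)C=CC(O[Si](C)(C)C)=C[C@@H]2C1(C)C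
F5 | step 2 | (4aS,8aS)-1,1,4a-trimethyl-3,4,4a,8a-tetrahydronaphthalene-2,7(1H,8H)-dione | O=C1C=C[C@]2(C)CCC(=O)C(C)(C)[C@H]2C1
F6 | step 2 | (4aR,8aS)-6-iodo-1,1,4a-trimethyl-3,4,4a,8a-tetrahydronaphthalene-2,7(1H,8H)-dione | O=C1C(I)=C[C@]2(C)CCC(=O)C(C)(C)[C@H]2C1
F7 | step 3 | trimethyl[(3-methylbut-2-en-2-yl)oxy]silane | CC(C)=C(C)O[Si](C)(C)C
F8 | step 3 | 3-[(1S,6S)-4,6-dimethyl-6-(prop-2-en-1-yl)-3-(trimethylsilyloxy)cyclohexa-2,4-dien-1-yl]-3-methylbutan-2-one | C=CC[C@@]1(C)C=C(C)C(O[Si](C)(C)C)=C[C@@H]1C(C)(C)C(C)=O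
F9 | step 3 | trimethyl{[(3S,4S)-4,6-dimethyl-3-[2-methyl-3-(trimethylsilyloxy)but-3-en-2-yl]-4-(prop-2-en-1-yl)cyclohexa-1,5-dien-1-yl]oxy}silane | C=CC[C@@]1(C)C=C(C)C(O[Si](C)(C)C)=C[C@@H]1C(C)(C)C(=C)O[Si](C)(C)C
F10 | step 3 | [(4aS,8aS)-3,4a,8,8-tetramethyl-4a,5,8,8a-tetrahydronaphthalene-2,7-diyl]bis(oxy)bis(trimethylsilane) | C[Si](C)(C)OC1=CC[C@@]2(C)C=C(C)C(O[Si](C)(C)C)=C[C@@H]2C1(C)C
F11 | step 1 | 2-bromo-4,6-dimethylphenol | Cc1cc(C)c(O)c(Br)c1
F12 | step 1 | rac-2-bromo-4,6-dimethyl-4-(prop-2-en-1-yl)cyclohexa-2,5-dien-1-one (racemate) | C=CCC1(C)C=C(C)C(=O)C(Br)=C1
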